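**Strategy.** The cyclohexene (C1 = carbinol carbon bearing CH2OBz, C2 and C5 = benzoyloxy carbons, C3=C4, C6 = free carbinol) is cut at C4–C5. An intramolecular Nozaki–Hiyama–Kishi addition of a (Z)-alkenyl iodide to an aldehyde exploits C5 as an allylic carbinol flanked by alkene carbon C4 and oxygenated C6. In one operation it closes the ring, locks the Z-alkene in as C3=C4 and sets C5 under control of C6. The precursor is an acyclic (Z)-6-iodohex-5-enose whose cis C1/C6 oxygens form an acetonide and whose C2–O/CH2–O pair forms a silylene. Its all-cis C2–C1–C6 triad is drawn from C2/C3 of D-mannose by a formaldehyde aldol and an acetylide addition.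

Key step: step 7

Atom mapping used below (target numbering throughout): mannose carbons M1, M2, M3, M4 become C2, C1, C6, C5; the formaldehyde carbon becomes the CH2OBz carbon; the two acetylide carbons become C3 and C4; M5 and M6 are excised in step 6.

Step 1
Reactants: 1 2,3:5,6-di-O-isopropylidene-α-D-mannofuranose; 2 formaldehyde
Product: 3 2-C-(hydroxymethyl)-2,3:5,6-di-O-isopropylidene-D-mannofuranose (anomeric mixture)
Conditions: 37% aq. HCHO, K2CO3, MeOH, 65 °C
Reagents that add atoms: formaldehyde (2), C=O
Why: Crossed aldol hydroxymethylation under thermodynamic control: the lactol opens to its aldehyde, K2CO3 enolizes M2, formaldehyde adds, and only the epimer whose formyl carbon is cis to the M4 oxygen on the dioxolane can re-close to the cis-fused furanose lactol, which fixes the quaternary carbon (future C1) with its oxygen in place and shields the aldehyde from Cannizzaro reduction.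

Step 2
Reactants: 3 2-C-(hydroxymethyl)-2,3:5,6-di-O-isopropylidene-D-mannofuranose; 4 ethynylmagnesium bromide
Product: 5 alkynyl triol, 1,2-dideoxy-4-C-(hydroxymethyl)-4,5:7,8-di-O-isopropylidene-D-glycero-D-talo-oct-1-ynitol (3R)
Conditions: HC≡CMgBr (5 equiv), THF, 0 to 40 °C; aq. NH4Cl
Reagents that add atoms: ethynylmagnesium bromide (4), C#C[Mg]Br
Why: Grignard addition to the ring-opened aldehyde tautomer, in which attack anti to the bulky dioxolane carbon (Felkin–Anh or CH2O–Mg chelate arrangement) should give the erythro (3R) propargylic alcohol (future C2), the sense known for acetylide additions to 2,3-O-isopropylidene furanoses.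

Step 3
Reactants: 5 alkynyl triol
Product: 6 silylene alkyne, the di-tert-butylsilylene of 5 bridging the propargylic oxygen and the branch CH2O (hydroxyl on the future C5 free)
Conditions: tBu2Si(OTf)2, 2,6-lutidine, CH2Cl2, −20 to 0 °C
Reagents that add atoms: di-tert-butylsilyl bis(trifluoromethanesulfonate), CC(C)(C)[Si](OS(=O)(=O)C(F)(F)F)(OS(=O)(=O)C(F)(F)F)C(C)(C)C
Why: Silylene protection of a 1,3-diol: only the propargylic OH and the branch CH2OH can close a six-membered 1,3-dioxa-2-silinane (any ring through the third hydroxyl would be seven-membered), so the hydroxyl needed for the later glycol cleavage stays free.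

Step 4
Reactants: 6 silylene alkyne
Product: 7 iodoalkyne, the 1-iodo derivative of 6
Conditions: NIS, AgNO3 (10 mol%), acetone, rt, dark
Reagents that add atoms: N-iodosuccinimide, O=C1CCC(=O)N1I
Why: Silver-catalysed electrophilic iodination of the terminal alkyne (silver acetylide, then iodine transfer from NIS) should give the 1-iodoalkyne without touching the free hydroxyl, the silylene or the acetals.

Step 5
Reactants: 7 iodoalkyne
Product: 8 (Z)-iodoalkene, the (Z)-1-iodo-oct-1-enitol corresponding to 7
Conditions: 2-nitrobenzenesulfonyl hydrazide, Et3N, THF/iPrOH, rt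
Reagents that add atoms: none
Why: Diimide generated in the flask transfers H2 suprafacially to the iodoalkyne (diimide semi-reduction), which should give the (Z)-iodoalkene with the C–I bond intact.

Step 6
Reactants: 8 (Z)-iodoalkene
Product: 10 (Z)-iodoalkenyl aldehyde, via triol 9 (not isolated)
Conditions: H5IO6 (2.5 equiv), EtOAc, rt
Reagents that add atoms: none
Why: Periodic acid first hydrolyses the exposed terminal dioxolane to triol 9 and then cleaves the 1,2,3-triol twice (Malaprade glycol cleavage), excising M5 and M6 as formic acid and formaldehyde and leaving the future C5 as the aldehyde, while the hindered spiro-dioxolane and the silylene should persist.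

Step 7
Reactants: 10 (Z)-iodoalkenyl aldehyde
Product: 12 tricyclic (5R)-cyclohexenol, via alkenylchromium dichloride 11 (not isolated)
Conditions: CrCl2 (6 equiv), NiCl2 (2 mol%), degassed DMF, 0.005 M, rt; aq. work-up
Reagents that add atoms: none
Why: NiCl2 is reduced by CrCl2 (divalent chromium) to zerovalent nickel, which inserts into the C4–I bond with retention of the Z geometry; transmetalation to trivalent chromium gives alkenylchromium dichloride 11, whose C4 adds to the C5 aldehyde and forges the C4–C5 bond. The closest known reaction type is the intramolecular Nozaki–Hiyama–Kishi reaction, which has been used to close sugar-derived (Z)-iodoalkenyl aldehydes to polyoxygenated cyclohexenols. The carbocycle closes in the 6-exo-trig mode, the carbonyl oxygen staying outside the new ring. The new stereocenter C5 is controlled by C6 and by a conformational lock: the trans-fused silinane forces the C1–CH2 bond equatorial, hence O1 axial and O6 equatorial on the forming half-chair, so the chromium-bound carbonyl oxygen should take the pseudo-equatorial position to avoid a syn-axial clash with O1, placing the 5-OH trans to O6 (5R). The step needs chemoselective addition to the aldehyde (no free hydroxyl is present, so no lactol can form, and silylene and acetonide are inert to organochromium reagents) and cyclization over oligomerization, secured by high dilution and by the silinane chair that already holds C3 and C6 gauche.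

Step 8
Reactants: 12 tricyclic (5R)-cyclohexenol
Product: 13 acetonide triol, 1-(hydroxymethyl)cyclohex-3-ene-1,2,5,6-tetrol 1,6-O-isopropylidene acetal with target configuration
Conditions: HF·pyridine, pyridine, THF, 0 °C to rt
Reagents that add atoms: none
Why: Fluoride cleaves both Si–O bonds of the silylene (desilylation) under buffered conditions that should leave the acetonide and the allylic alcohol untouched, exposing exactly the three hydroxyls that carry benzoates in the target.

Step 9
Reactants: 13 acetonide triol
Product: 14 tribenzoate acetonide, the 2-O,5-O and CH2O tribenzoate of 13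
Conditions: BzCl (4 equiv), pyridine, DMAP (cat.), CH2Cl2, 0 °C to rt
Reagents that add atoms: benzoyl chloride, O=C(Cl)c1ccccc1
Why: DMAP-catalysed acylation of the primary and the two allylic secondary hydroxyls while O1 and O6 are masked in the acetonide, so the complete benzoate pattern is installed in one operation.

Step 10
Reactants: 14 tribenzoate acetonide
Product: 15 [(1S,2R,5R,6S)-2,5-bis(benzoyloxy)-1,6-dihydroxycyclohex-3-en-1-yl]methyl benzoate (CNP0128482.1)
Conditions: TFA/H2O (9:1), CH2Cl2, 0 °C
Reagents that add atoms: none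
Why: Acid-catalysed hydrolysis of the isopropylidene acetal releases the cis C1/C6 diol, and acidic conditions at 0 °C should disfavour benzoyl migration and touch no stereocenter.

**Compound list**

1 | 2,3:5,6-di-O-isopropylidene-α-D-mannofuranose | O[C@@H]1[C@H]2OC(C)(C)O[C@H]2[C@@H]([C@H]2COC(C)(C)O2)O1 | starting material
2 | formaldehyde (37% aqueous) | C=O | starting material
3 | 2-C-(hydroxymethyl)-2,3:5,6-di-O-isopropylidene-D-mannofuranose (anomeric mixture) | OC1[C@@]2(CO)OC(C)(C)O[C@H]2[C@@H]([C@H]2COC(C)(C)O2)O1 | intermediate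
4 | ethynylmagnesium bromide (0.5 M in THF) | C#C[Mg]Br | starting material
5 | (3R)-1,2-dideoxy-4-C-(hydroxymethyl)-4,5:7,8-di-O-isopropylidene-D-glycero-D-talo-oct-1-ynitol (alkynyl triol) | C#C[C@@H](O)[C@@]1(CO)OC(C)(C)O[C@H]1[C@H](O)[C@H]1COC(C)(C)O1 | intermediate
6 | di-tert-butylsilylene of 5 across the propargylic oxygen and the branch CH2O (silylene alkyne, one free secondary OH) | C#C[C@H]1O[Si](C(C)(C)C)(C(C)(C)C)OC[C@@]12OC(C)(C)O[C@H]2[C@H](O)[C@H]1COC(C)(C)O1 | intermediate
7 | 1-iodoalkyne derived from 6 | IC#C[C@H]1O[Si](C(C)(C)C)(C(C)(C)C)OC[C@@]12OC(C)(C)O[C@H]2[C@H](O)[C@H]1COC(C)(C)O1 | intermediate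
8 | (Z)-1-iodoalkene derived from 7 | I/C=C\[C@H]1O[Si](C(C)(C)C)(C(C)(C)C)OC[C@@]12OC(C)(C)O[C@H]2[C@H](O)[C@H]1COC(C)(C)O1 | intermediate
9 | triol from 8 after loss of the terminal acetonide | I/C=C\[C@H]1O[Si](C(C)(C)C)(C(C)(C)C)OC[C@@]12OC(C)(C)O[C@H]2[C@H](O)[C@H](O)CO | intermediate (not isolated)
10 | (Z)-5,6-dideoxy-3-C-(hydroxymethyl)-6-iodo-2,3-O-isopropylidene-D-ribo-hex-5-enose, 4-O and branch CH2O bridged by di-tert-butylsilylene (aldehyde) | I/C=C\[C@H]1O[Si](C(C)(C)C)(C(C)(C)C)OC[C@@]12OC(C)(C)O[C@H]2C=O | intermediate
11 | alkenylchromium dichloride from 10 (trivalent chromium in place of iodine) | Cl[Cr](Cl)/C=C\[C@H]1O[Si](C(C)(C)C)(C(C)(C)C)OC[C@@]12OC(C)(C)O[C@H]2C=O | intermediate (not isolated)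
12 | tricyclic (5R)-cyclohexenol: cyclohex-3-ene with 5-OH, 1,6-O-isopropylidene and di-tert-butylsilylene across 2-O and the C1 CH2O | O[C@@H]1C=C[C@H]2O[Si](C(C)(C)C)(C(C)(C)C)OC[C@@]23OC(C)(C)O[C@@H]13 | intermediate
13 | 1-(hydroxymethyl)cyclohex-3-ene-1,2,5,6-tetrol 1,6-O-isopropylidene acetal, target configuration (acetonide triol) | O[C@@H]1C=C[C@@H](O)[C@@]2(CO)OC(C)(C)O[C@@H]12 | intermediate
14 | tribenzoate acetonide (benzoates on 2-O, 5-O and CH2O; 1,6-O-isopropylidene) | O=C(c1ccccc1)O[C@@H]1C=C[C@@H](OC(=O)c3ccccc3)[C@@]2(COC(=O)c3ccccc3)OC(C)(C)O[C@@H]12 | intermediate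
15 | [(1S,2R,5R,6S)-2,5-bis(benzoyloxy)-1,6-dihydroxycyclohex-3-en-1-yl]methyl benzoate | O=C(OC[C@@]1(O)[C@H](OC(=O)c2ccccc2)C=C[C@@H](OC(=O)c2ccccc2)[C@@H]1O)c1ccccc1 | target

**Step count**

Total steps: 10. Longest linear sequence: 10 steps (1 to 15).

**Steps most likely to fail**

Step 7. The ring closure may proceed with poor or reversed facial selectivity at the aldehyde carbon, so that the 5-OH ends up cis to O6. The fallback corrects C5 after the closure instead of relying on the closure itself. It sets out from aldehyde 10: the same cyclization delivers the (5S)-cyclohexenol F1, whose only free hydroxyl is inverted by a Mitsunobu esterification (PPh3, DIAD, benzoic acid, THF) to the (5R)-benzoate F2. HF·pyridine then removes the silylene to give the 5-O-benzoyl diol F3, and dibenzoylation (BzCl, pyridine, DMAP) comes back to the route at tribenzoate 14.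

Step 2. The acetylide may add with poor facial selectivity, giving a mixture of propargylic epimers. The fallback replaces substrate control by reagent control. It sets out from 5 obtained in admixture with its (3S)-epimer F4: MnO2 in CH2Cl2 oxidises the propargylic hydroxyl of both epimers selectively to the ynone F5. This is reduced at once with (S)-2-methyl-CBS-oxazaborolidine and BH3·SMe2 (THF, −40 °C, alkyne as the small group), which should return the (3R)-alcohol and comes back to the route at 5.

Step 6. The acidic oxidant may also open the spiro-dioxolane or the silylene, or hydrate and over-oxidise the α-alkoxy aldehyde. The fallback makes the aldehyde by a neutral alcohol oxidation in a four-carbon series that never carries the terminal dioxolane. It sets out from formaldehyde 2 and ethynylmagnesium bromide 4: commercial 2,3-O-isopropylidene-L-erythrofuranose F6 is hydroxymethylated with 2 (K2CO3, MeOH, 65 °C) to the branched lactol F7, and 4 adds to give the alkynyl triol F8. tBu2Si(OTf)2 with 2,6-lutidine gives the silylene alcohol F9, NIS with AgNO3 the iodoalkyne F10, and diimide the (Z)-iodoalkenyl alcohol F11. Dess–Martin periodinane (CH2Cl2, NaHCO3) then oxidises the primary hydroxyl, which comes back to the route at aldehyde 10.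

**Further compounds**

F1 | step 7 | (5S)-epimer of tricyclic cyclohexenol 12 | O[C@H]1C=C[C@H]2O[Si](C(C)(C)C)(C(C)(C)C)OC[C@@]23OC(C)(C)O[C@@H]13
F2 | step 7 | (5R)-benzoate of the silylene acetonide | O=C(c1ccccc1)O[C@@H]1C=C[C@H]2O[Si](C(C)(C)C)(C(C)(C)C)OC[C@@]23OC(C)(C)O[C@@H]13
F3 | step 7 | 5-O-benzoyl acetonide diol (free 2-OH and CH2OH) | O=C(c1ccccc1)O[C@@H]1C=C[C@@H](O)[C@@]2(CO)OC(C)(C)O[C@@H]12
F4 | step 2 | (3S)-epimer of alkynyl triol 5 | C#C[C@H](O)[C@@]1(CO)OC(C)(C)O[C@H]1[C@H](O)[C@H]1COC(C)(C)O1
F5 | step 2 | ynone from oxidation of the propargylic alcohol of 5 and F4 | C#CC(=O)[C@@]1(CO)OC(C)(C)O[C@H]1[C@H](O)[C@H]1COC(C)(C)O1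
F6 | step 6 | 2,3-O-isopropylidene-L-erythrofuranose | OC1[C@H]2OC(C)(C)O[C@H]2CO1
F7 | step 6 | 2-C-(hydroxymethyl)-2,3-O-isopropylidene-L-erythrofuranose | OC1[C@@]2(CO)OC(C)(C)O[C@H]2CO1
F8 | step 6 | alkynyl triol of the four-carbon series | C#C[C@@H](O)[C@@]1(CO)OC(C)(C)O[C@H]1CO
F9 | step 6 | silylene alkyne with free primary alcohol | C#C[C@H]1O[Si](C(C)(C)C)(C(C)(C)C)OC[C@@]12OC(C)(C)O[C@H]2CO
F10 | step 6 | iodoalkyne with free primary alcohol | IC#C[C@H]1O[Si](C(C)(C)C)(C(C)(C)C)OC[C@@]12OC(C)(C)O[C@H]2CO
F11 | step 6 | (Z)-iodoalkenyl primary alcohol | I/C=C\[C@H]1O[Si](C(C)(C)C)(C(C)(C)C)OC[C@@]12OC(C)(C)O[C@H]2CO
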